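**Plan**
- Key feature and cut: in ring F the ring oxygen O1'' is an alkyl aryl ether joining benzylic C2'' to ring E carbon C8a''. Cutting O1''–C8a'' opens ring F to an acyclic all-anti C2''–C3''–C4'' triol carrying ring D on C2'' and a 2-bromoaryl ring E on C4''.
- Further cuts: C2''–ring D (aryllithium plus aldehyde), C4–ring D (Friedel–Crafts capture of the upper C4 cation by a ring D phenol), C2''–C3'' of the chain (anti γ-silylallylboration of the ring E aldehyde), and O1–C2 of ring C (chalcone epoxide).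
- Forward order: ring C is built first (chalcone, epoxide, dihydroflavonol, flavan-3,4-diol ether), ring D is attached at C4 and its hydroxyl is turned into the carbanion site, the C2''–C4'' chain is joined, ring F is closed last, then deprotection.
- Stereochemistry: C3 from poly-L-leucine epoxidation, C2 by trans ring closure, C4 by arene attack anti to O3; C4'' and C3'' from isopinocampheyl-controlled anti allylboration, C2'' by Felkin–Anh addition; the ring F closure creates no stereocentre.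

Key step: step 16

Remark: unprimed locants and rings A, B, C belong to the upper flavan, ring D is the linking pyrogallol ring, double-primed locants belong to the lower flavan (heterocycle F, benzo ring E); nine hydroxyls travel as benzyl ethers; the isopinocampheyl antipode in step 12 is assigned by analogy with allyl transfer from the same borane; compound 1 and the step 12 reagents are taken as purchasable.

Step 1
Reactants: 1 1-[4-(benzyloxy)-2-hydroxyphenyl]ethanone
Product: 2 1-[4-(benzyloxy)-2-(methoxymethoxy)phenyl]ethanone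
Conditions: NaH, MOMCl, DMF, 0 °C → rt
Reagents that add atoms: chloromethyl methyl ether, COCCl
Why: Williamson etherification of the sodium phenoxide with the chloromethyl ether masks the chelated 2-hydroxyl, which would otherwise let the chalcone close to a racemic flavanone under base.

Step 2
Reactants: 2 1-[4-(benzyloxy)-2-(methoxymethoxy)phenyl]ethanone; 3 3,4,5-tris(benzyloxy)benzaldehyde
Product: 5 (E)-1-[4-(benzyloxy)-2-(methoxymethoxy)phenyl]-3-[3,4,5-tris(benzyloxy)phenyl]prop-2-en-1-one, via aldol adduct 4 (not isolated)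
Conditions: KOH, EtOH/THF, rt
Reagents that add atoms: none
Why: Claisen–Schmidt condensation of the methyl ketone enolate with the non-enolisable aldehyde, the aldol adduct losing water by E1cB elimination, gives the conjugated E-enone under thermodynamic control.

Step 3
Reactants: 5 (E)-1-[4-(benzyloxy)-2-(methoxymethoxy)phenyl]-3-[3,4,5-tris(benzyloxy)phenyl]prop-2-en-1-one
Product: 6 [4-(benzyloxy)-2-(methoxymethoxy)phenyl]{(2R,3S)-3-[3,4,5-tris(benzyloxy)phenyl]oxiran-2-yl}methanone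
Conditions: poly-L-leucine, urea–H2O2, DBU, THF, rt
Reagents that add atoms: urea–hydrogen peroxide, NC(N)=O.OO
Why: Juliá–Colonna epoxidation (Weitz–Scheffer conjugate addition of hydroperoxide steered by the helical poly-L-leucine) is expected to give the trans (2R,3S)-epoxy ketone, as it does for other 2'-alkoxymethoxy chalcones, and this fixes the carbon that becomes C3.

Step 4
Reactants: 6 [4-(benzyloxy)-2-(methoxymethoxy)phenyl]{(2R,3S)-3-[3,4,5-tris(benzyloxy)phenyl]oxiran-2-yl}methanone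
Product: 8 (2R,3R)-7-(benzyloxy)-3-hydroxy-2-[3,4,5-tris(benzyloxy)phenyl]chroman-4-one, via 2'-hydroxy epoxide 7 (not isolated)
Conditions: conc. HCl, MeOH/THF, 55 °C
Reagents that add atoms: none
Why: acid removes the acetal and the freed phenol opens the epoxide at the benzylic carbon in a 6-endo ring closure (the usual passage from chalcone epoxides to dihydroflavonols), so the α-carbon keeps its configuration as C3 (R) and C2 is set trans to it (R), whether the opening is concerted with inversion or runs through the benzylic cation.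

Step 5
Reactants: 8 (2R,3R)-7-(benzyloxy)-3-hydroxy-2-[3,4,5-tris(benzyloxy)phenyl]chroman-4-one
Product: 9 (2R,3S,4R)-7-(benzyloxy)-2-[3,4,5-tris(benzyloxy)phenyl]chromane-3,4-diol
Conditions: NaBH4, MeOH/THF, 0 °C
Reagents that add atoms: none
Why: borohydride reduction of the chromanone with axial hydride delivery should give the 2,3-trans-3,4-trans diol (4R), and the C4 configuration is of no consequence because this carbon is ionised in step 8.

Step 6
Reactants: 9 (2R,3S,4R)-7-(benzyloxy)-2-[3,4,5-tris(benzyloxy)phenyl]chromane-3,4-diol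
Product: 10 (2R,3S,4R)-3,4,7-tris(benzyloxy)-2-[3,4,5-tris(benzyloxy)phenyl]chromane
Conditions: NaH, BnBr, DMF, 0 °C → rt
Reagents that add atoms: benzyl bromide, BrCc1ccccc1
Why: double Williamson benzylation protects O3 for the rest of the route and turns O4 into an ether leaving group for the C4 ionisation.

Step 7
Reactants: 3 3,4,5-tris(benzyloxy)benzaldehyde
Product: 12 3,4,5-tris(benzyloxy)phenol, via aryl formate 11 (not isolated)
Conditions: mCPBA, CH2Cl2, rt; then K2CO3 (cat.), MeOH, rt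
Reagents that add atoms: 3-chloroperoxybenzoic acid, OOC(=O)c1cccc(Cl)c1
Why: Baeyer–Villiger (Dakin-type) oxidation of the electron-rich benzaldehyde occurs with aryl migration to the formate, whose methanolysis gives the tetra-oxygenated phenol that becomes ring D.

Step 8
Reactants: 10 (2R,3S,4R)-3,4,7-tris(benzyloxy)-2-[3,4,5-tris(benzyloxy)phenyl]chromane; 12 3,4,5-tris(benzyloxy)phenol
Product: 13 3,4,5-tris(benzyloxy)-2-{(2R,3S,4S)-3,7-bis(benzyloxy)-2-[3,4,5-tris(benzyloxy)phenyl]chroman-4-yl}phenol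
Conditions: TMSOTf (0.5 equiv), 12 (3 equiv), CH2Cl2, −40 → 0 °C
Reagents that add atoms: none
Why: Friedel–Crafts alkylation in which the Lewis acid ionises the 4-benzyloxy group to the C4 benzylic cation stabilised by O1 and the 7-benzyloxy group, and the phenol, which is more nucleophilic than rings A and B so that self-condensation is outrun, attacks through its only free ortho carbon anti to the 3-benzyloxy group, which sets C4 (S) in the 3,4-trans sense.

Step 9
Reactants: 13 3,4,5-tris(benzyloxy)-2-{(2R,3S,4S)-3,7-bis(benzyloxy)-2-[3,4,5-tris(benzyloxy)phenyl]chroman-4-yl}phenol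
Product: 14 3,4,5-tris(benzyloxy)-2-{(2R,3S,4S)-3,7-bis(benzyloxy)-2-[3,4,5-tris(benzyloxy)phenyl]chroman-4-yl}phenyl trifluoromethanesulfonate
Conditions: Tf2O, pyridine, CH2Cl2, 0 °C
Reagents that add atoms: trifluoromethanesulfonic anhydride, O=S(=O)(OS(=O)(=O)C(F)(F)F)C(F)(F)F
Why: O-sulfonylation with triflic anhydride turns the activating hydroxyl, which sits exactly on the ring D carbon that must later carry C2'', into a leaving group for palladium catalysis.

Step 10
Reactants: 14 3,4,5-tris(benzyloxy)-2-{(2R,3S,4S)-3,7-bis(benzyloxy)-2-[3,4,5-tris(benzyloxy)phenyl]chroman-4-yl}phenyl trifluoromethanesulfonate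
Product: 15 (2R,3S,4S)-3,7-bis(benzyloxy)-2-[3,4,5-tris(benzyloxy)phenyl]-4-[2,3,4-tris(benzyloxy)-6-(trimethylstannyl)phenyl]chromane
Conditions: Me3SnSnMe3, Pd(PPh3)4 (5 mol %), LiCl, 1,4-dioxane, 100 °C
Reagents that add atoms: hexamethylditin, C[Sn](C)(C)[Sn](C)(C)C
Why: palladium-catalysed stannylation of the aryl triflate with the distannane (Stille-type cycle of oxidative addition to zerovalent palladium, tin-to-palladium transmetalation and reductive elimination, with chloride assisting the triflate) gives a stable precursor of the ring D carbanion.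

Step 11
Reactants: 16 2-bromo-4-hydroxybenzaldehyde
Product: 17 4-(benzyloxy)-2-bromobenzaldehyde
Conditions: BnBr, K2CO3, DMF, rt
Reagents that add atoms: benzyl bromide, BrCc1ccccc1
Why: Williamson benzylation of the phenoxide protects the ring E hydroxyl as the same ether used elsewhere.

Step 12
Reactants: 17 4-(benzyloxy)-2-bromobenzaldehyde
Product: 19 (1S,2R)-1-[4-(benzyloxy)-2-bromophenyl]but-3-ene-1,2-diol, via boron-bound β-silyl alcohol 18 (not isolated)
Conditions: allyl(diisopropylamino)dimethylsilane, n-BuLi, TMEDA, Et2O, 0 °C; (+)-B-methoxydiisopinocampheylborane, −78 °C; BF3·OEt2; 17, −78 °C; then 30% H2O2, KF, KHCO3, THF/MeOH, rt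
Reagents that add atoms: allyl(diisopropylamino)dimethylsilane, C=CC[Si](C)(C)N(C(C)C)C(C)C; hydrogen peroxide, OO
Why: Brown-type allylboration with the (E)-γ-silylallyl diisopinocampheylborane (from (−)-α-pinene) passes through a chair Zimmerman–Traxler transition state in which the isopinocampheyl groups direct attack to the Re face of the aldehyde and the E geometry gives the anti adduct, and Tamao–Fleming oxidation then replaces silicon by hydroxyl with retention, so C4'' (1S) and C3'' (2R) are set together in the erythro sense without any substitution at the ionisable benzylic carbon.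

Step 13
Reactants: 19 (1S,2R)-1-[4-(benzyloxy)-2-bromophenyl]but-3-ene-1,2-diol
Product: 20 (4S,5R)-4-[4-(benzyloxy)-2-bromophenyl]-5-ethenyl-2,2-dimethyl-1,3-dioxolane
Conditions: 2,2-dimethoxypropane, PPTS (cat.), CH2Cl2, rt
Reagents that add atoms: 2,2-dimethoxypropane, COC(C)(C)OC
Why: acid-catalysed transketalisation gives the cis-4,5-disubstituted dioxolane, which protects O3'' and O4'' and holds the future C2'' arm and ring E on one face of a five-membered ring.

Step 14
Reactants: 20 (4S,5R)-4-[4-(benzyloxy)-2-bromophenyl]-5-ethenyl-2,2-dimethyl-1,3-dioxolane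
Product: 22 (4S,5S)-5-[4-(benzyloxy)-2-bromophenyl]-2,2-dimethyl-1,3-dioxolane-4-carbaldehyde, via secondary ozonide 21 (not isolated)
Conditions: O3, CH2Cl2, −78 °C; then PPh3, −78 °C → rt; used crude
Reagents that add atoms: ozone, [O-][O+]=O
Why: ozonolysis with reductive work-up cuts the terminal alkene to the aldehyde carbon C2'' under neutral conditions, so the epimerisable cis α-alkoxy aldehyde never meets base.

Step 15
Reactants: 15 (2R,3S,4S)-3,7-bis(benzyloxy)-2-[3,4,5-tris(benzyloxy)phenyl]-4-[2,3,4-tris(benzyloxy)-6-(trimethylstannyl)phenyl]chromane; 22 (4S,5S)-5-[4-(benzyloxy)-2-bromophenyl]-2,2-dimethyl-1,3-dioxolane-4-carbaldehyde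
Product: 24 (R)-{3,4,5-tris(benzyloxy)-2-[(2R,3S,4S)-3,7-bis(benzyloxy)-2-[3,4,5-tris(benzyloxy)phenyl]chroman-4-yl]phenyl}[(4R,5S)-5-[4-(benzyloxy)-2-bromophenyl]-2,2-dimethyl-1,3-dioxolan-4-yl]methanol, via ring D aryllithium 23 (not isolated)
Conditions: 15, MeLi, THF, −78 → −40 °C; then 22 (1.3 equiv), −78 °C; aq. NH4Cl
Reagents that add atoms: none
Why: tin–lithium exchange gives the ring D aryllithium, whose 1,2-addition to the aldehyde is faster than bromine–lithium exchange at ring E and should follow the polar Felkin–Anh model (attack anti to the α C–O bond, reinforced by the cis aryl group), which sets C2'' as the (R)-carbinol anti to O3''.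

Step 16
Reactants: 24 (R)-{3,4,5-tris(benzyloxy)-2-[(2R,3S,4S)-3,7-bis(benzyloxy)-2-[3,4,5-tris(benzyloxy)phenyl]chroman-4-yl]phenyl}[(4R,5S)-5-[4-(benzyloxy)-2-bromophenyl]-2,2-dimethyl-1,3-dioxolan-4-yl]methanol
Product: 25 (3aR,4R,9bS)-7-(benzyloxy)-2,2-dimethyl-4-{3,4,5-tris(benzyloxy)-2-[(2R,3S,4S)-3,7-bis(benzyloxy)-2-[3,4,5-tris(benzyloxy)phenyl]chroman-4-yl]phenyl}-3a,9b-dihydro-4H-[1,3]dioxolo[4,5-c]chromene (nona-O-benzyl 3'',4''-O-isopropylidene target)
Conditions: CuI (10 mol %), 3,4,7,8-tetramethyl-1,10-phenanthroline (20 mol %), Cs2CO3 (2 equiv), toluene, 110 °C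
Reagents that add atoms: none
Why: Cs2CO3 deprotonates the only free hydroxyl (C2''–OH), the phenanthroline-bound monovalent copper alkoxide undergoes intramolecular oxidative addition into the ring E C–Br bond, and reductive elimination from trivalent copper forms O1''–C8a''. The closest known reaction type is the ligand-accelerated Ullmann ether synthesis of secondary alcohols with aryl bromides, here in its intramolecular, chroman-forming version. Ring F (O1''–C2''–C3''–C4''–C4a''–C8a'') closes in a six-membered exo mode at the aryl carbon. No stereocentre is formed and no bond to C2'', C3'' or C4'' is broken, so the configurations set in steps 12 and 15 pass through unchanged and no benzylic cation is generated. Only chemoselectivity is needed: the ketal ties up O3'' (which would otherwise close a five-membered ring) and O4'', O3 is benzylated, and the cis-dioxolane holds the alkoxide arm and the aryl bromide on the same face, so cyclisation should outrun intermolecular coupling, oxidation of the alkoxide and hydrodebromination.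

Step 17
Reactants: 25 nona-O-benzyl 3'',4''-O-isopropylidene target
Product: 26 (2R,3S,4S)-7-(benzyloxy)-2-{3,4,5-tris(benzyloxy)-2-[(2R,3S,4S)-3,7-bis(benzyloxy)-2-[3,4,5-tris(benzyloxy)phenyl]chroman-4-yl]phenyl}chromane-3,4-diol (nona-O-benzyl target)
Conditions: AcOH/H2O/THF (4:1:1), 40 °C
Reagents that add atoms: none
Why: ketal hydrolysis through the tertiary oxocarbenium ion is far faster than ionisation of the C4''–O bond, which the neighbouring C3'' oxygen retards, so the cis-diol should be released without epimerisation at C4''.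

Step 18
Reactants: 26 nona-O-benzyl target
Product: 27 (2R,3S,4S)-2-{3,4,5-trihydroxy-2-[(2R,3S,4S)-3,7-dihydroxy-2-(3,4,5-trihydroxyphenyl)chroman-4-yl]phenyl}chromane-3,4,7-triol (CNP0205451.3)
Conditions: H2 (1 atm), Pd(OH)2/C, THF/MeOH, rt
Reagents that add atoms: none
Why: catalytic hydrogenolysis cleaves all nine benzyl ethers under neutral conditions, under which the free benzylic C4''–OH, the ring C–O bonds and the C4–ring D bond are expected to survive, and gives the target.

**Compound list**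

1 | 1-[4-(benzyloxy)-2-hydroxyphenyl]ethanone | CC(=O)c1ccc(OCc2ccccc2)cc1O | starting material
2 | 1-[4-(benzyloxy)-2-(methoxymethoxy)phenyl]ethanone | CC(=O)c1ccc(OCc2ccccc2)cc1OCOC | intermediate
3 | 3,4,5-tris(benzyloxy)benzaldehyde | O=Cc1cc(OCc2ccccc2)c(OCc2ccccc2)c(OCc2ccccc2)c1 | starting material
4 | 1-[4-(benzyloxy)-2-(methoxymethoxy)phenyl]-3-hydroxy-3-[3,4,5-tris(benzyloxy)phenyl]propan-1-one (racemic aldol adduct) | COCOc1cc(OCc2ccccc2)ccc1C(=O)CC(O)c1cc(OCc2ccccc2)c(OCc2ccccc2)c(OCc2ccccc2)c1 | intermediate (not isolated)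
5 | (E)-1-[4-(benzyloxy)-2-(methoxymethoxy)phenyl]-3-[3,4,5-tris(benzyloxy)phenyl]prop-2-en-1-one | COCOc1cc(OCc2ccccc2)ccc1C(=O)/C=C/c1cc(OCc2ccccc2)c(OCc2ccccc2)c(OCc2ccccc2)c1 | intermediate
6 | [4-(benzyloxy)-2-(methoxymethoxy)phenyl]{(2R,3S)-3-[3,4,5-tris(benzyloxy)phenyl]oxiran-2-yl}methanone | COCOc1cc(OCc2ccccc2)ccc1C(=O)[C@@H]1O[C@H]1c1cc(OCc2ccccc2)c(OCc2ccccc2)c(OCc2ccccc2)c1 | intermediate
7 | [4-(benzyloxy)-2-hydroxyphenyl]{(2R,3S)-3-[3,4,5-tris(benzyloxy)phenyl]oxiran-2-yl}methanone | Oc1cc(OCc2ccccc2)ccc1C(=O)[C@@H]1O[C@H]1c1cc(OCc2ccccc2)c(OCc2ccccc2)c(OCc2ccccc2)c1 | intermediate (not isolated)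
8 | (2R,3R)-7-(benzyloxy)-3-hydroxy-2-[3,4,5-tris(benzyloxy)phenyl]chroman-4-one | c7ccccc7COc1ccc2c(c1)O[C@H](c3cc(OCc7ccccc7)c(OCc7ccccc7)c(OCc7ccccc7)c3)[C@@H](O)C2=O | intermediate
9 | (2R,3S,4R)-7-(benzyloxy)-2-[3,4,5-tris(benzyloxy)phenyl]chromane-3,4-diol | c7ccccc7COc1ccc2c(c1)O[C@H](c3cc(OCc7ccccc7)c(OCc7ccccc7)c(OCc7ccccc7)c3)[C@@H](O)[C@@H]2O | intermediate
10 | (2R,3S,4R)-3,4,7-tris(benzyloxy)-2-[3,4,5-tris(benzyloxy)phenyl]chromane | c7ccccc7COc1ccc2c(c1)O[C@H](c3cc(OCc7ccccc7)c(OCc7ccccc7)c(OCc7ccccc7)c3)[C@@H](OCc7ccccc7)[C@@H]2OCc7ccccc7 | intermediate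
11 | 3,4,5-tris(benzyloxy)phenyl formate | O=COc1cc(OCc2ccccc2)c(OCc2ccccc2)c(OCc2ccccc2)c1 | intermediate (not isolated)
12 | 3,4,5-tris(benzyloxy)phenol | Oc1cc(OCc2ccccc2)c(OCc2ccccc2)c(OCc2ccccc2)c1 | intermediate
13 | 3,4,5-tris(benzyloxy)-2-{(2R,3S,4S)-3,7-bis(benzyloxy)-2-[3,4,5-tris(benzyloxy)phenyl]chroman-4-yl}phenol | c7ccccc7COc1ccc2c(c1)O[C@H](c3cc(OCc7ccccc7)c(OCc7ccccc7)c(OCc7ccccc7)c3)[C@@H](OCc7ccccc7)[C@@H]2c4c(O)cc(OCc7ccccc7)c(OCc7ccccc7)c4OCc7ccccc7 | intermediate
14 | 3,4,5-tris(benzyloxy)-2-{(2R,3S,4S)-3,7-bis(benzyloxy)-2-[3,4,5-tris(benzyloxy)phenyl]chroman-4-yl}phenyl trifluoromethanesulfonate | c7ccccc7COc1ccc2c(c1)O[C@H](c3cc(OCc7ccccc7)c(OCc7ccccc7)c(OCc7ccccc7)c3)[C@@H](OCc7ccccc7)[C@@H]2c4c(OS(=O)(=O)C(F)(F)F)cc(OCc7ccccc7)c(OCc7ccccc7)c4OCc7ccccc7 | intermediate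
15 | (2R,3S,4S)-3,7-bis(benzyloxy)-2-[3,4,5-tris(benzyloxy)phenyl]-4-[2,3,4-tris(benzyloxy)-6-(trimethylstannyl)phenyl]chromane | c7ccccc7COc1ccc2c(c1)O[C@H](c3cc(OCc7ccccc7)c(OCc7ccccc7)c(OCc7ccccc7)c3)[C@@H](OCc7ccccc7)[C@@H]2c4c([Sn](C)(C)C)cc(OCc7ccccc7)c(OCc7ccccc7)c4OCc7ccccc7 | intermediate
16 | 2-bromo-4-hydroxybenzaldehyde | O=Cc1ccc(O)cc1Br | starting material
17 | 4-(benzyloxy)-2-bromobenzaldehyde | O=Cc1ccc(OCc2ccccc2)cc1Br | intermediate
18 | O-diisopinocampheylboryl derivative of (1S,2R)-1-[4-(benzyloxy)-2-bromophenyl]-2-[(diisopropylamino)dimethylsilyl]but-3-en-1-ol (isopinocampheyl groups from (−)-α-pinene, drawn without their stereodescriptors) | Brc1cc(OCc2ccccc2)ccc1[C@H](OB(C1CC2CC(C1C)C2(C)C)C1CC2CC(C1C)C2(C)C)[C@H]([Si](C)(C)N(C(C)C)C(C)C)C=C | intermediate (not isolated)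
19 | (1S,2R)-1-[4-(benzyloxy)-2-bromophenyl]but-3-ene-1,2-diol | Brc1cc(OCc2ccccc2)ccc1[C@H](O)[C@H](O)C=C | intermediate
20 | (4S,5R)-4-[4-(benzyloxy)-2-bromophenyl]-5-ethenyl-2,2-dimethyl-1,3-dioxolane | Brc1cc(OCc2ccccc2)ccc1[C@@H]1OC(C)(C)O[C@@H]1C=C | intermediate
21 | 3-{(4S,5S)-5-[4-(benzyloxy)-2-bromophenyl]-2,2-dimethyl-1,3-dioxolan-4-yl}-1,2,4-trioxolane (secondary ozonide, trioxolane carbon unassigned) | Brc1cc(OCc2ccccc2)ccc1[C@@H]1OC(C)(C)O[C@@H]1C1OCOO1 | intermediate (not isolated)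
22 | (4S,5S)-5-[4-(benzyloxy)-2-bromophenyl]-2,2-dimethyl-1,3-dioxolane-4-carbaldehyde | Brc1cc(OCc2ccccc2)ccc1[C@@H]1OC(C)(C)O[C@@H]1C=O | intermediate
23 | (2R,3S,4S)-3,7-bis(benzyloxy)-4-[2,3,4-tris(benzyloxy)-6-lithiophenyl]-2-[3,4,5-tris(benzyloxy)phenyl]chromane | c7ccccc7COc1ccc2c(c1)O[C@H](c3cc(OCc7ccccc7)c(OCc7ccccc7)c(OCc7ccccc7)c3)[C@@H](OCc7ccccc7)[C@@H]2c4c([Li])cc(OCc7ccccc7)c(OCc7ccccc7)c4OCc7ccccc7 | intermediate (not isolated)
24 | (R)-{3,4,5-tris(benzyloxy)-2-[(2R,3S,4S)-3,7-bis(benzyloxy)-2-[3,4,5-tris(benzyloxy)phenyl]chroman-4-yl]phenyl}[(4R,5S)-5-[4-(benzyloxy)-2-bromophenyl]-2,2-dimethyl-1,3-dioxolan-4-yl]methanol | c7ccccc7COc1ccc2c(c1)O[C@H](c3cc(OCc7ccccc7)c(OCc7ccccc7)c(OCc7ccccc7)c3)[C@@H](OCc7ccccc7)[C@@H]2c4c([C@@H](O)[C@H]5OC(C)(C)O[C@H]5c6ccc(OCc7ccccc7)cc6Br)cc(OCc7ccccc7)c(OCc7ccccc7)c4OCc7ccccc7 | intermediate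
25 | (3aR,4R,9bS)-7-(benzyloxy)-2,2-dimethyl-4-{3,4,5-tris(benzyloxy)-2-[(2R,3S,4S)-3,7-bis(benzyloxy)-2-[3,4,5-tris(benzyloxy)phenyl]chroman-4-yl]phenyl}-3a,9b-dihydro-4H-[1,3]dioxolo[4,5-c]chromene | c7ccccc7COc1ccc2c(c1)O[C@H](c3cc(OCc7ccccc7)c(OCc7ccccc7)c(OCc7ccccc7)c3)[C@@H](OCc7ccccc7)[C@@H]2c4c([C@H]2Oc3cc(OCc7ccccc7)ccc3[C@H](O5)[C@@H]2OC5(C)C)cc(OCc7ccccc7)c(OCc7ccccc7)c4OCc7ccccc7 | intermediate
26 | (2R,3S,4S)-7-(benzyloxy)-2-{3,4,5-tris(benzyloxy)-2-[(2R,3S,4S)-3,7-bis(benzyloxy)-2-[3,4,5-tris(benzyloxy)phenyl]chroman-4-yl]phenyl}chromane-3,4-diol | c7ccccc7COc1ccc2c(c1)O[C@H](c3cc(OCc7ccccc7)c(OCc7ccccc7)c(OCc7ccccc7)c3)[C@@H](OCc7ccccc7)[C@@H]2c4c([C@H]2Oc3cc(OCc7ccccc7)ccc3[C@H](O)[C@@H]2O)cc(OCc7ccccc7)c(OCc7ccccc7)c4OCc7ccccc7 | intermediate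
27 | (2R,3S,4S)-2-{3,4,5-trihydroxy-2-[(2R,3S,4S)-3,7-dihydroxy-2-(3,4,5-trihydroxyphenyl)chroman-4-yl]phenyl}chromane-3,4,7-triol | Oc1ccc2c(c1)O[C@H](c1cc(O)c(O)c(O)c1)[C@@H](O)[C@@H]2c1c([C@H]2Oc3cc(O)ccc3[C@H](O)[C@@H]2O)cc(O)c(O)c1O | target

**Count and risks**

Total steps: 18. Longest linear sequence: 13 steps (steps 1–6, 8–10, 15–18).

Step 15. What may go wrong: poor facial selectivity in the addition of the hindered ring D aryllithium, with some enolisation of the cis aldehyde, so that the C2'' carbinol forms as a mixture. Fallback: setting out from 15 and 22, the addition is run without regard to selectivity, which gives 24 together with its C2'' epimer, the (S)-carbinol F1. The mixture is oxidised with Dess–Martin periodinane and NaHCO3 in CH2Cl2 to the aryl ketone F2. F2 is then reduced with Zn(BH4)2 in Et2O at −30 °C; zinc chelates the carbonyl oxygen and the α-oxygen O3'', hydride enters from the open face of the chelate, and the anti (R)-carbinol results. The sequence comes back to the route at 24, with C2'' now set by reduction and not by addition.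

Step 16. What may go wrong: oxidation of the copper-bound benzylic alkoxide to the ketone, or hydrodebromination of ring E, outpacing C–O bond formation at the hindered alkoxide. Fallback: setting out from 24, the same O1''–C8a'' bond is made by palladium-catalysed intramolecular etherification (Buchwald–Hartwig type) with Pd(OAc)2, 2-(di-tert-butylphosphino)-1,1'-binaphthyl and Cs2CO3 in toluene at 70 °C. Here zerovalent palladium inserts into the C–Br bond first, the alkoxide then binds, and the bulky phosphine drives C–O reductive elimination from divalent palladium ahead of β-hydride loss. The fallback comes back directly at 25 and makes no new compound (F0).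

Step 4. What may go wrong: acid-mediated opening of the epoxide diverting to aryl migration, retro-aldol cleavage or solvolysis products in place of the 6-endo closure. Fallback: setting out from 6, phenylmethanethiol and SnCl4 in CH2Cl2 at −20 °C open the epoxide at the benzylic carbon and remove the methoxymethyl group, giving the α-hydroxy β-sulfanyl ketone (2S)-3-(benzylsulfanyl)-1-[4-(benzyloxy)-2-hydroxyphenyl]-2-hydroxy-3-[3,4,5-tris(benzyloxy)phenyl]propan-1-one F3. AgBF4 in CH2Cl2 at 0 °C then abstracts the thiolate and the phenol closes ring C trans to the retained C3 hydroxyl, coming back to the route at 8.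

**Further compounds**

F1 | step 15 | (S)-{3,4,5-tris(benzyloxy)-2-[(2R,3S,4S)-3,7-bis(benzyloxy)-2-[3,4,5-tris(benzyloxy)phenyl]chroman-4-yl]phenyl}[(4R,5S)-5-[4-(benzyloxy)-2-bromophenyl]-2,2-dimethyl-1,3-dioxolan-4-yl]methanol | c7ccccc7COc1ccc2c(c1)O[C@H](c3cc(OCc7ccccc7)c(OCc7ccccc7)c(OCc7ccccc7)c3)[C@@H](OCc7ccccc7)[C@@H]2c4c([C@H](O)[C@H]5OC(C)(C)O[C@H]5c6ccc(OCc7ccccc7)cc6Br)cc(OCc7ccccc7)c(OCc7ccccc7)c4OCc7ccccc7
F2 | step 15 | {3,4,5-tris(benzyloxy)-2-[(2R,3S,4S)-3,7-bis(benzyloxy)-2-[3,4,5-tris(benzyloxy)phenyl]chroman-4-yl]phenyl}[(4S,5S)-5-[4-(benzyloxy)-2-bromophenyl]-2,2-dimethyl-1,3-dioxolan-4-yl]methanone | c7ccccc7COc1ccc2c(c1)O[C@H](c3cc(OCc7ccccc7)c(OCc7ccccc7)c(OCc7ccccc7)c3)[C@@H](OCc7ccccc7)[C@@H]2c4c(C(=O)[C@H]5OC(C)(C)O[C@H]5c6ccc(OCc7ccccc7)cc6Br)cc(OCc7ccccc7)c(OCc7ccccc7)c4OCc7ccccc7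
F0 | step 16 | none | none
F3 | step 4 | (2S)-3-(benzylsulfanyl)-1-[4-(benzyloxy)-2-hydroxyphenyl]-2-hydroxy-3-[3,4,5-tris(benzyloxy)phenyl]propan-1-one (sulfur-bearing carbon unassigned) | Oc1cc(OCc2ccccc2)ccc1C(=O)[C@H](O)C(SCc1ccccc1)c1cc(OCc2ccccc2)c(OCc2ccccc2)c(OCc2ccccc2)c1
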